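The constants used here are made up; what happens was integrated by code.

You are taking over flasks with a small charge of free enzyme, 0.01 mol% on the starting material, with capture agent beside it.

| setting | epsilon | delta | beta | alpha |
|---|---|---|---|---|
| starting material | 0.10 M | 0.10 M (fed, over 1.50 min) | 0.10 M | 0.10 M |
| second substrate | 0.600 equiv | 0.600 equiv | 0.600 equiv (fed, over 1.50 min) | 0.600 equiv |
| capture agent | 0.0300 M | 0.0300 M | 0.0300 M | 0.0300 M |
| free enzyme | 0.01 mol% | 0.01 mol% | 0.01 mol% | 0.01 mol% |
| time | 3.0 min | 3.0 min | 3.0 min |  |
| remark | everything together in a closed stirred flask, run for 3.0 min | a stirred flask in which starting material is dosed at a steady rate over 1.50 min without added volume, worked up at 3.0 min | all but second substrate at the start; second substrate goes in evenly over 1.50 min, the run ends at 3.0 min | one stirred flow tank at steady state, fed with the mixture as stated, mean residence time 3.0 min |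

    capture agent + second complex → trapped intermediate (k1 = 7200 /M/s)
    first complex → loaded enzyme + first product (k2 = 52 /s)
    second complex → free enzyme + target (k3 = 110 /s)
    second substrate + loaded enzyme ⇌ second complex (K4 = 34 /M, k4 = 2.4 × 10⁵ /M/s)
    starting material + free enzyme ⇌ first complex (K5 = 12 /M, k5 = 21000 /M/s)
    free enzyme + target → free enzyme + over-reaction product A (k6 = 950 /M/s)
    target → over-reaction product B (k7 = 1.9 × 10⁻⁵ /s)

- the stated concentrations are those of everything mixed, before any reaction; amounts are the same in each set-up
- the feed brings no volume worth counting
- the share counts what is present at the end, not what went on to other products
- run time (epsilon): 3.0 min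

1. the set-up with the highest share of target in all that became target or over-reaction product A or trapped intermediate, at the outlet or at the end ("none" if the first two lie within 2 percentage points) (epsilon / delta / beta / alpha / none)
2. share of target in all that became target or over-reaction product A or trapped intermediate, at the outlet or at the end, epsilon
3. share of target in all that became target or over-reaction product A or trapped intermediate, at the outlet or at the end, delta
4. share of target in all that became target or over-reaction product A or trapped intermediate, at the outlet or at the end, beta
5. share of target in all that became target or over-reaction product A or trapped intermediate, at the outlet or at the end, alpha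

1. In the flask now: the free enzyme charge, E = 1.00 × 10⁻⁵ M, meets capture agent at 0.0300 M, far more than E. So capture is a pseudo-first-order exit from second complex, with constant 216 /s. The other exit, to target, has constant 110 /s.

2. Both exits draw on the same second complex, so target and trapped intermediate form in the ratio of those constants at each moment, whatever the return to loaded enzyme does. Keep L = −0.293, the common logarithm of target formed per trapped intermediate formed.

3. When you come: undoing the logarithm gives 0.509 target per enzyme, because each enzyme is trapped once. I therefore expect target at 0.00509% of the starting material charged, first product at 1.51 × 10⁻⁵ M, and starting material near its charge. The share is 33.7%.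

4. Do not touch the capture agent: its concentration stands inside L. Dosing stands outside L, so this reckoning gives 33.7% for epsilon, delta, beta and alpha before any target goes on to over-reaction product A, and I commit to no winner. Do not wait for more target: the scheme has no way back from trapped intermediate. Loss to over-reaction product B is slow, its half-life of 10 h being long against 3.0 min.

5. The forecast gives 33.67% for epsilon, 33.5% for delta, 33.67% for beta and 33.66% for alpha, with best none, reasoning that “So all enzyme ends up trapped”. Its delta stands below my unreduced figure.

6. The simulation gives 33.7% for epsilon, 33.5% for delta, 33.7% for beta and 33.7% for alpha, with best none. A neighbouring flask is like beta but holds capture agent at 0.0075 M. The same reckoning moves L to 0.309, which is 2.04 target per enzyme and a share of 67.1%. Simulated, that flask gives 67.0%, with trapped intermediate at 100% of the catalyst charged and target at 0.0203% of the starting material charged after 3.00 min.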